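| setting | maple | alder | flask |
|---|---|---|---|
| starting material | 0.050 M | 0.034 M | 0.050 M |
| coupling partner | 0.050 M | 0.050 M | 0.0500 M |
| remark | the very flask that is asked about, followed so far | run made earlier |  |
| time |  |  | 3.0 h |

- maple (time / min: double product / %, first product / %): 8.00: 13, 27; 15.0: 17, 31; 25.0: 22, 34; 30.0: 30, 36; 40.0: 29, 30; 50.0: 29, 31
- alder (time / h: double product / %, first product / %): 0.417: 29, 26; 0.833: 41, 25; 1.33: 45, 22; 1.50: 45, 24; 2.00: 43, 23; 2.50: 43, 24; 3.00: 45, 25

(readings scatter by 2 percentage points)

1. why nothing more happens at 3.0 h, or that something still does (the coupling partner has run out first / all of the starting material has reacted / it is still moving)
2. double product at 3.0 h, in percent of the starting material charged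
3. first product at 3.0 h, in percent of the starting material charged

- what is said of double product includes crystals
- crystals is a solid; its amount is given per volume of the solution
- the numbers in the tables scatter by 2 percentage points (one standard deviation)
- on the list of suspects stand: starting material <-> dormant form; coupling partner + first product -> double product; starting material + coupling partner -> first product; crystals <-> double product; coupling partner + double product -> triple product
- the reaction counts as stopped when no species that holds the starting material changes by six tenths of a point or more over the second half of the time

1. At 8.00 min, the first maple reading, I already saw 27% first product and 13% double product, more of the former. Starting material and coupling partner met quickly.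

2. Between 25.0 min and 30.0 min the maple double product read 22%, then 30%, while first product read 34%, then 36%. This was the stretch to watch: both readings were still rising.

3. At 40.0 min and 50.0 min the maple readings stood flat within the scatter of 2 percentage points. Alder did the same from 1.33 h to 3.00 h.

4. At 50.0 min in maple, the coupling partner charged, less one equivalent per first product and two per double product, left 11.0% of the starting material charged. I called this the partner gap.

5. I took [coupling partner] to have ended in the products. Triple product holds 3 equivalents, so the gap gave 3.67% triple product, a rough figure. That left 36.3% as starting material or dormant form. Flat readings with so much unused pointed to the coupling partner as limiting reagent.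

6. I committed to the last two maple readings averaged: 29.0% double product and 30.5% first product.

The forecast gave the coupling partner has run out first, with 29.5% double product (27.5% to 32%) and 31% first product (29% to 33.5%), slightly above mine: “The partner has therefore run out”.

The flask gave the coupling partner has run out first, with 28.5% double product and 30.1% first product at 3.0 h.

    starting material ⇌ dormant form (K = 0.980, k = 0.0110 s⁻¹)
    coupling partner + first product → double product (k = 0.0410 L mol⁻¹ s⁻¹)
    starting material + coupling partner → first product (k = 0.0580 L mol⁻¹ s⁻¹)
    crystals ⇌ double product, rate k4*(cs4 - [double product]) while solid is left; crystals form when [double product] > cs4 (solubility = 4.30 mM, k = 0.0670 s⁻¹)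
    coupling partner + double product → triple product (k = 0.0200 L mol⁻¹ s⁻¹)

In this flask [coupling partner] stood at 0% of its charge at 3.00 h. The partner gap from these answers was 12.9%, which gave 4.31% triple product, and the flask held 4.31%. The neighbouring flask had 0.085 M starting material and 0.588 equiv of coupling partner. It ended with [coupling partner] at 0%, 28.8% first product and 13.1% double product. Its gap was 3.74%, which gave 1.25% triple product, and that flask held 1.25%.

The earlier runs and the new flask were generated by integration from invented constants; the scatter is artificial.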